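I began with the rate. Four flasks with the same charge stood at different temperatures for the same time, and two earlier runs were at hand.

all flasks: starting material 0.10 M

| run | protic impurity | temperature | remark | time |
|---|---|---|---|---|
| autumn | 0.067 M | 55 °C | run made earlier |  |
| midnight | 0.15 M | 90 °C | run made earlier |  |
| teal | 0.100 M | 120 °C |  | 6.0 d |
| ochre | 0.100 M | 100 °C |  | 6.0 d |
| amber | 0.100 M | 80 °C |  | 6.0 d |
| grey | 0.100 M | 60 °C |  | 6.0 d |

| run | time / d | ring / % |
|---|---|---|
| autumn | 15.0 | 29.7 |
| autumn | 30.0 | 29.3 |
| autumn | 40.0 | 27.0 |
| autumn | 60.0 | 24.1 |
| autumn | 80.0 | 21.9 |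
| autumn | 100 | 19.4 |
| midnight | 1.04 | 22.3 |
| midnight | 2.00 | 19.7 |
| midnight | 4.00 | 12.7 |
| midnight | 6.00 | 12.6 |
| midnight | 8.00 | 11.9 |
| midnight | 20.0 | 11.9 |

(scatter of a reading: 1 percentage point)



* the flask that comes out highest in amount of ring, in percent of the starting material charged, or "all alike" when all lie within 1.5 percentage points (teal / ochre / amber / grey / all alike)
* ring at the end, in percent of the starting material charged, teal
* ring at the end, in percent of the starting material charged, ochre
* ring at the end, in percent of the starting material charged, amber
* ring at the end, in percent of the starting material charged, grey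

From its first reading to its last, the autumn run lost ring at a fractional rate of 0.00501 d⁻¹. In the midnight run, the excess of ring over its last reading of 11.9 % fell at 0.867 d⁻¹ between the first and third readings, a rough reading: at the third reading that excess was 0.8 percentage points, against a scatter of 1 point. The two runs also differ in protic impurity; I lumped that with temperature and let the rate grow by a constant factor per degree, which gave 0.0105 d⁻¹ for grey.

Over 6.0 d that makes 0.0628. This product of fractional loss rate and time, the loss number, was my measure of relaxation: in a first-order relaxation the excess over the final level shrinks by the exponential of its negative, though my autumn rate was read on ring itself, not on an excess. Amber came to 1.19, which keeps 30.4 % of the excess, and ochre to 22.7, so I expected ochre at its level. For grey the number stayed below one, so I took the first autumn reading, reduced it, and reckoned 27.9 % of ring.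

The forecast named grey highest, with 20.5 % for teal, 17.5 % for ochre, 20 % for amber and 27 % for grey, holding that “grey has barely decayed”. My grey stood a little above its figure.

The flasks gave 25.6 % for teal, 17.1 % for ochre, 18.9 % for amber and 29.5 % for grey, so grey came out highest, and teal stood above the forecast's figure.

    starting material → ring (k = 2.54 × 10⁻⁵ s⁻¹, Ea = 104 kJ mol⁻¹)
    2 starting material → open dimer (k = 4.37 × 10⁻⁴ M⁻¹ s⁻¹, Ea = 97.0 kJ mol⁻¹)
    starting material + protic impurity → quenched substrate (k = 1.11 × 10⁻⁴ M⁻¹ s⁻¹, Ea = 97.0 kJ mol⁻¹)
    ring ⇌ isomer of the product (K = 2.83, k = 1.54 × 10⁻⁶ s⁻¹, Ea = 119 kJ mol⁻¹, ΔH = −44.0 kJ mol⁻¹)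
    (constants at 80 °C)

In grey, the path to open dimer had 83 % of its turnover up to the asked time behind it after 1.20 d, and the path to ring had 85 % behind it after 3.00 d, and starting material stood at 2.99 % after 6.00 d. At 6.00 d in grey, ring was still made 2.29 times faster than it was used up, each step taken net, and the relaxation half-life of ring and isomer of the product by their step alone, 51.9 d, was long against the time. Grey's isomer of the product made up 5.12 % of ring and isomer of the product together, against a loss number of 6.28 %.

A neighbour of grey charged with 0.040 M of starting material had the same temperature and time, so I again took the loss number, 6.28 %, as the share of isomer of the product in its ring and isomer of the product together. Computed, that neighbour held 40.5 % of ring and 2.09 % of isomer of the product, a share of 4.91 %.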